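**Plan**
- Retrosynthesis: the phenolic C–O bond is cut first (back to an aldehyde by Baeyer–Villiger oxidation, then to ring C–H by Vilsmeier–Haack formylation). Next comes the C9–C10 bond of the chain (C1 on the ring), and last the ring–C1 bond.
- Forward: aryl bromide 1 and dibromide 2 give, through Grignard 3, the ω-bromononyl arene 4. Tetradecyl Grignard 5 then joins C9 to C10 and completes all 31 carbons in 6.
- The missing oxygen follows: formylation (iminium 7) to aldehyde 8, then Baeyer–Villiger oxidation (formate 9) and methanolysis to phenol 10.
- Enabling feature: C9 and C10 are unbranched CH2 groups far from any functional group, so they pair as primary bromide and primary Grignard at the final oxidation level. The benzene ring carries only its two OMe groups (ring C3, C5) at that point, with the acidic O–H of ring C2 held back as C–H. Ring C2 (para to the C5 OMe, ortho to the C3 OMe) takes the electrophile later.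
- Stereochemistry: none to set; the target has no stereocentre and no C=C.

Key step: step 2

Assumption: tetradecylmagnesium chloride 5 is taken as the commercial THF solution; made from 1-chlorotetradecane and magnesium it should behave identically.

**Step 1**
Reactants: 1 1-bromo-3,5-dimethoxybenzene; 2 1,9-dibromononane (3 equiv)
Product: 4 1-(9-bromononyl)-3,5-dimethoxybenzene, via arylmagnesium bromide 3 (not isolated)
Conditions: Mg, cat. I2, THF, reflux; then added slowly to 2, Li2CuCl4 (3 mol %), NMP, THF, 0 °C → rt
Reagents that add atoms: none
Why: Copper-catalysed Kumada-type (Kochi) alkylation of an aryl Grignard with a primary bromide; inverse addition into excess symmetric dibromide should hold the reaction at monosubstitution, and the excess 2 is recovered by distillation.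

**Step 2**
Reactants: 4 1-(9-bromononyl)-3,5-dimethoxybenzene; 5 tetradecylmagnesium chloride (1.5 equiv)
Product: 6 1,3-dimethoxy-5-tricosylbenzene
Conditions: Li2CuCl4 (3 mol %), NMP (4 equiv), THF, 0 °C → rt, slow addition of 5
Reagents that add atoms: none
Why: Grignard 5 reduces the copper salt to Cu(I) and transmetalates to a tetradecylcuprate, which attacks the primary C–Br of 4 in an SN2-type oxidative addition; the resulting dialkyl-Cu(III) reductively eliminates the C9–C10 C(sp3)–C(sp3) bond. The closest known reaction type is the Kochi–Tamura/Cahiez copper-catalysed coupling of alkyl Grignard reagents with primary alkyl bromides, the standard way to build long lipid chains. No ring is closed and no stereocentre is formed. The step needs cross-coupling to win over Wurtz homocoupling, β-hydride elimination and halogen–magnesium exchange; unbranched primary carbons at both ends, NMP and slow addition of 5 should secure this. Chemoselectivity is secured by the substrate, whose ring carries only inert aryl methyl ethers and no acidic O–H, because the phenol oxygen is not yet present. The step delivers the complete carbon skeleton directly at the final oxidation level of the chain.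

**Step 3**
Reactants: 6 1,3-dimethoxy-5-tricosylbenzene
Product: 8 2,4-dimethoxy-6-tricosylbenzaldehyde, via aryl iminium chloride 7 (not isolated)
Conditions: POCl3, DMF, ClCH2CH2Cl, 0 → 70 °C; then H2O, 50 °C
Reagents that add atoms: N,N-dimethylformamide, CN(C)C=O; water, O
Why: Vilsmeier–Haack formylation; the bulky chloroiminium ion should attack the ring carbon para to one OMe and ortho to the other rather than the crowded carbon between the two OMe groups, as is known for orcinol and olivetol dimethyl ethers, and the cosolvent keeps the waxy arene in solution.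

**Step 4**
Reactants: 8 2,4-dimethoxy-6-tricosylbenzaldehyde
Product: 10 2,4-dimethoxy-6-tricosylphenol, via aryl formate 9 (not isolated)
Conditions: mCPBA (1.2 equiv), CH2Cl2, 0 °C → rt; then K2CO3 (cat.), MeOH–THF, rt, argon
Reagents that add atoms: mCPBA (3-chloroperoxybenzoic acid), OOC(=O)c1cccc(Cl)c1
Why: Baeyer–Villiger (Dakin-type) oxidation in which the electron-rich 2,4-dimethoxyaryl group migrates in preference to hydrogen to give the aryl formate, which methanolysis cleaves to the phenol; argon guards the electron-rich phenol against air oxidation.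

**Compound list**
1 | 1-bromo-3,5-dimethoxybenzene | COc1cc(Br)cc(OC)c1 | starting material
2 | 1,9-dibromononane | BrCCCCCCCCCBr | starting material
3 | (3,5-dimethoxyphenyl)magnesium bromide (formed in the flask) | COc1cc([Mg]Br)cc(OC)c1 | intermediate
4 | 1-(9-bromononyl)-3,5-dimethoxybenzene | COc1cc(CCCCCCCCCBr)cc(OC)c1 | intermediate
5 | tetradecylmagnesium chloride | CCCCCCCCCCCCCC[Mg]Cl | starting material
6 | 1,3-dimethoxy-5-tricosylbenzene | CCCCCCCCCCCCCCCCCCCCCCCc1cc(OC)cc(OC)c1 | intermediate
7 | N-[(2,4-dimethoxy-6-tricosylphenyl)methylidene]-N-methylmethanaminium chloride (formed in the flask) | CCCCCCCCCCCCCCCCCCCCCCCc1cc(OC)cc(OC)c1C=[N+](C)C.[Cl-] | intermediate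
8 | 2,4-dimethoxy-6-tricosylbenzaldehyde | CCCCCCCCCCCCCCCCCCCCCCCc1cc(OC)cc(OC)c1C=O | intermediate
9 | 2,4-dimethoxy-6-tricosylphenyl formate (formed in the flask) | CCCCCCCCCCCCCCCCCCCCCCCc1cc(OC)cc(OC)c1OC=O | intermediate
10 | 2,4-dimethoxy-6-tricosylphenol (CNP0228278.0) | CCCCCCCCCCCCCCCCCCCCCCCc1cc(OC)cc(OC)c1O | target

Total step count: 4. Longest linear sequence: 4 steps (1 → 4 → 6 → 8 → 10).

**Steps most likely to fail**

Step 1. Double arylation of the dibromide and bromine–magnesium exchange between the aryl Grignard and the alkyl bromide may erode the monoalkylation; aryl copper species are also sluggish nucleophiles. The fallback sets out from 1 and comes back at 4. Sonogashira coupling of 1 with non-8-yn-1-ol (Pd(PPh3)2Cl2, CuI, Et3N, 70 °C) should give 9-(3,5-dimethoxyphenyl)non-8-yn-1-ol F1. Hydrogenation (H2, Pd/C, EtOAc) should give 9-(3,5-dimethoxyphenyl)nonan-1-ol F2. Appel bromination (CBr4, PPh3, CH2Cl2) should then return to 4.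

Step 3. Formylation may stall because the waxy arene separates from the polar medium, and site selectivity may be poor if the iminium ion also attacks between the two OMe groups. The fallback sets out from 6 and comes back at 10, bypassing 8. Bromination with NBS in CH2Cl2 at 0 °C, where the substrate is soluble and the small electrophile is known to go para to OMe, should give 2-bromo-1,5-dimethoxy-3-tricosylbenzene F3. Bromine–lithium exchange (n-BuLi, THF–hexane, −40 °C) should give (2,4-dimethoxy-6-tricosylphenyl)lithium F4. Trapping with B(OMe)3 should give lithium (2,4-dimethoxy-6-tricosylphenyl)trimethoxyborate F5. Oxidation in the same flask (H2O2, aq NaOH, 0 °C) should give 10.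

Step 2. Wurtz-type homocoupling of the Grignard reagent, halogen–magnesium exchange and reduction or elimination of the bromide may compete with cross-coupling. The fallback sets out from 4 and comes back at 6, forming the same C9–C10 bond as a C(sp3)–C(sp) bond. Deprotonation of tetradec-1-yne (n-BuLi, THF, −78 °C) gives lithium tetradec-1-yn-1-ide F6. Alkylation with 4 in THF–DMPU (0 °C → rt) should give 1,3-dimethoxy-5-(tricos-10-yn-1-yl)benzene F7. Hydrogenation (H2, Pd/C, EtOAc) should return to 6.

**Further compounds**
F1 | step 1 | 9-(3,5-dimethoxyphenyl)non-8-yn-1-ol | OCCCCCCCC#Cc1cc(OC)cc(OC)c1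
F2 | step 1 | 9-(3,5-dimethoxyphenyl)nonan-1-ol | OCCCCCCCCCc1cc(OC)cc(OC)c1
F3 | step 3 | 2-bromo-1,5-dimethoxy-3-tricosylbenzene | CCCCCCCCCCCCCCCCCCCCCCCc1cc(OC)cc(OC)c1Br
F4 | step 3 | (2,4-dimethoxy-6-tricosylphenyl)lithium | CCCCCCCCCCCCCCCCCCCCCCCc1cc(OC)cc(OC)c1[Li]
F5 | step 3 | lithium (2,4-dimethoxy-6-tricosylphenyl)trimethoxyborate | CCCCCCCCCCCCCCCCCCCCCCCc1cc(OC)cc(OC)c1[B-](OC)(OC)OC.[Li+]
F6 | step 2 | lithium tetradec-1-yn-1-ide | CCCCCCCCCCCCC#C[Li]
F7 | step 2 | 1,3-dimethoxy-5-(tricos-10-yn-1-yl)benzene | CCCCCCCCCCCCC#CCCCCCCCCCc1cc(OC)cc(OC)c1
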